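Multiply the partner charge by the elapsed time before comparing flasks.

| flask | starting material | partner | second substrate | precatalyst | remark | time |
|---|---|---|---|---|---|---|
| amber | 0.41 M | 0.19 M | 0.41 M | 4.1 mM | run made earlier |  |
| green | 0.41 M | 1.6 M | 0.41 M | 4.1 mM | run made earlier |  |
| zeta | 0.41 M | 0.250 M | 0.410 M | 4.1 mM |  | 2.5 min |
| delta | 0.41 M | 0.500 M | 0.410 M | 4.1 mM |  | 2.5 min |
| gamma | 0.41 M | 1.00 M | 0.410 M | 4.1 mM |  | 2.5 min |
| theta | 0.41 M | 2.00 M | 0.410 M | 4.1 mM |  | 2.5 min |

| run | time / min | target / % |
|---|---|---|
| amber | 0.200 | 0.7 |
| amber | 0.500 | 0 |
| amber | 1.00 | 0.3 |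
| amber | 2.50 | 2.6 |
| green | 0.333 | 1.9 |
| green | 0.833 | 15.8 |
| green | 1.50 | 34.3 |
| green | 2.50 | 59.2 |

(readings scatter by 1 percentage point)
- the analysis behind the earlier runs scatters by 1 percentage point, standard deviation
- "hardly changes" means that all values lie within two and a half points (for a concentration: within two and a half percent of the largest)
1. amount of target at the end, in percent of the starting material charged for zeta, delta, gamma, theta, in this order
2. how that number moves from the first to the last of them (falls all the way / rises, then falls / rises all the way / falls, then rises / hardly changes)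

Starting material and partner gave the target in flasks that also held second substrate and precatalyst. I called c(partner) × t the dose, with c(partner) as charged. Amber at 2.50 min had a dose of 0.475 M·min and read 2.6 %. Green at 0.333 min had 0.533 M·min and read 1.9 %. With a scatter of 1 percentage point, those two readings agreed, so I took equal dose to mean equal target. That gave zeta 0.625 M·min, delta 1.25 M·min, gamma 2.50 M·min and theta 5.00 M·min, and this end-of-run dose is what I carried forward.

Green's doses were 0.533 M·min, 1.33 M·min and 2.40 M·min, with readings of 1.9 %, 15.8 % and 34.3 %. I expected zeta above the first reading, delta below the second and gamma above the third.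

Theta's dose lay beyond green's last one, so I worked with the fraction left, counting as left whatever had not become target. Its negative logarithm, L, grew in green as dose to the power 1.48 over the last two readings. This gave theta an L of 1.25, or 71.3 % target.

The forecast gave 4 %, 12 %, 31 % and 73 %, so its theta stood above mine, and its shape was rises all the way: “Nothing in the data shows inhibition up to 1.6 M, so I expect a steady rise”.

    starting material + partner + catalyst → catalyst + target (k = 1.90 M⁻² s⁻¹)
    second substrate + partner + catalyst → catalyst + second product (k = 0.0710 M⁻² s⁻¹)
    partner + precatalyst → catalyst + spent reagent (k = 0.00760 M⁻¹ s⁻¹)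
    starting material → decomposition product (k = 1.40 × 10⁻⁵ s⁻¹)

The flasks gave 3.56 %, 12.1 %, 34.5 % and 71.5 %: rises all the way. Theta at 1.25 min had a dose of 2.50 M·min, the same as gamma at its end, 2.50 M·min. Theta then held 66.8 % of the catalyst charged as catalyst and 36.0 % target, against 65.7 % and 34.5 % in gamma at its end. Zeta at 25.0 min reached a dose of 6.25 M·min, above theta's end-of-run 5.00 M·min, yet held 48.5 % target against 71.5 % in theta at 2.50 min, with partner at 15.1 % of its charge in zeta against 84.2 % in theta.

The readings were computed for substances that don't exist, and the scatter is random.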